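Atom labels: rings A and C carry flavone numbering (O1, C2, C3, C4, C4a, C5 to C8, C8a), also on the corresponding carbons of open-chain and pyranone precursors; butenolide atoms are primed (O1', C2' to C5'). Compounds 1 to 19 are defined in the steps and the compound list; 8 is the precursor of the key step, 10 its product and 19 the target.

## Analysis of the target

Compound 19 is a flavone. Ring C is a 4-pyranone (O1, C2, C3, C4, C4a, C8a) fused to the benzo ring A (C4a, C5, C6, C7, C8, C8a), with phenyl ring B on C2, a methoxy group on C7, and C8 bonded to C3' of a 5,5-dimethylfuran-2(5H)-one. There is no stereocentre, and the C8–C3' axis is not expected to be configurationally stable, so no stereochemical relationship has to be set. The sensitive groups are the butenolide (a conjugate acceptor and a lactone that alkoxide or hydroxide opens) and the chromone C2 position, which hard nucleophiles attack. The butenolide is therefore best made last and under mild conditions. The difficulty is C8: it is the most crowded carbon of ring A, lies between two oxygen-bearing carbons, and must carry an sp2 carbon that is itself flanked on both sides. Electrophilic substitution of a 7-oxygenated flavone is divided between C6 and C8, and a cross-coupling at C8 would be a heavily ortho-substituted one. The strategy rests on the oxygen pattern: C2, C4, C8a and C7 carry oxygen and C5 does not, which is the pattern of a benzoyl-started chain of alternating carbonyl carbons folded by a C4a–C5 bond. In that chain C8 is the carbon between the C8a and C7 carbonyls, so a substituent can be put there by enolate alkylation before ring A exists. The carbonyls at C2, C4 and C8a can be held as a 6-phenyl-4-pyranone, which is ring C of 19 already made.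

## Retrosynthetic reasoning

**Butenolide (C3'=C4', C2'–O1', C3'–C4').** The C3'=C4' double bond of 19 is taken back to a C4' hydroxyl in lactone 17, which is eliminated through its sulfonate 18. The lactone C2'–O1' bond is then opened to the dihydroxy ester 16, carried as its silyl ether 15. The C3'–C4' bond is cut as an aldol union of arylacetate 11 with the α-silyloxy aldehyde 14. These cuts reduce the hindered C8 substituent to a CH2CO2Me arm and bring C4', C5', both methyl groups and O1' from one small aldehyde. Aldehyde 14 comes from hydroxy ester 12 by silylation (13) and partial reduction. The forward reactions must add a hindered ester enolate to an α-quaternary aldehyde, close the five-membered lactone and remove the C4' oxygen; the two transient stereocentres do not matter.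

**O–CH3 at C7.** Ether 11 is taken back to phenol 10. The free phenol is what the ring-forming step delivers, and it is more acidic than any C–H in 10, so the forward methylation is selective.

**C4a–C5 (the key cut).** Ring A of 10 is opened between C4a and C5, through the non-aromatic ring-closed stage 9, to the pyranone keto acetal 8. This is the only ring A bond whose cleavage leaves every oxygen on its final carbon, leaves ring C intact as a 4-pyranone, and needs no change of oxidation level, because C5 is held as an acetal. Cutting at C8–C8a or C4–C4a would destroy ring C as well, and the classical ring C disconnections leave the C8 problem untouched. The forward reaction has to make the pyranone carbon C4a attack C5 under acid and then aromatise by elimination alone.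

**C8–CH2.** The ester arm of 8 is removed as the bromo ester 7, leaving 6. C8 of 6 is flanked by the C7 ketone and the pyranone and is the most acidic carbon, so the forward step is a simple alkylation.

**C8–C7.** Keto acetal 6 is cut between C8 and C7 into pyranone 4 and ester 5. The 2-methyl group of 4 is vinylogously acidic and its anion reacts at the exocyclic carbon, so the forward step is a Claisen-type acylation.

**Ring C and C2–C3.** Pyranone 4 is opened at one ring C–O bond to triketone 3 (forward: cyclodehydration, only one pyranone possible). Triketone 3 is cut at C2–C3 into diketone 1 and the non-enolisable ester 2 (forward: acylation of the dianion of 1 at a terminal carbon).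

## Alternatives that were turned down

**Alternative 1:** The C8–C3' bond and the C8a–O bond are cut together. Ring A goes back to 3-methoxybenzyne A2, released by fluoride from the silyl triflate A1, and C3' becomes the carboxyl carbon of the unsaturated acid A3. In the forward key step the carboxylate oxygen of A3 adds to the aryne carbon remote from the methoxy group, the aryl anion next to the methoxy group takes the acyl carbon, and the ortho-hydroxyaryl enone closes by oxa-Michael addition to chromanone A4.
- For: aryne insertion into an acid C–O bond is a known reaction type, the methoxy group directs A2 reliably, and the crowded O/C/OMe pattern is set in one step from simple materials.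
- Against: A4 is far from 19. Its dimethyl carbon is bonded to the oxygen that must become O1 of ring C and not to the lactone oxygen, and the lactone carbonyl carbon C2' is missing. Ring C and ring B still have to be built onto a ring with no handle at the future C4a, where acylation would compete with C6.
- Comparison: alternative 1 is stronger on precedent for its key step. The chosen strategy offers a key step that delivers rings A and C with every oxygen in place and leaves only the butenolide to finish.

**Alternative 2:** The C8–C3' bond and the lactone O1'–C5' bond are cut, taking the butenolide back to the aryl propargyl ether acid A5, in which the C7 oxygen carries the CMe2–C≡C–CO2H chain. On heating, a propargyl Claisen shift would move the chain to C8 as the 2-aryl allenoic acid A6, whose carboxyl group would add to the far allene carbon to give the 7-hydroxy butenolide A7. O-Methylation of A7 gives 19.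
- For: the route is short, the flavone core is used ready-made, and [3,3] shifts of 7-O-allyl and 7-O-propargyl ethers of chromones are known to prefer C8. On step count this alternative is clearly stronger than the chosen route.
- Against: aryl 1,1-dimethylpropargyl ethers are the standard precursors of 2,2-dimethylchromenes. After the shift, the ortho-allenyl phenol normally undergoes a 1,5-hydrogen shift and oxa-6π closure, which would tie O7 and C5' into a pyran ring and use up the atoms needed for the lactone. Uncatalysed lactonisation of A6 at Claisen temperature is not assured, and the alkynoic acid may decarboxylate. Making the tertiary ether A5 also needs a propargylation and an alkyne carboxylation on the flavone.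
- Comparison: in place of brevity, the chosen strategy puts the C8 carbon in by enolate alkylation before ring A exists, so no pericyclic competition decides the fate of O7. The price is a longer sequence and an untested closure.

**Alternative 3:** Ring A is taken back to a cyclohexane-1,3-dione. The C4a–C4 and O1–C2 bonds of ring C are cut, giving the vinylogous ester A8, which already carries the butenolide between its two oxygenated carbons, and the alkynyl Weinreb amide A9. In the forward key step the kinetic lithium enolate of A8 is acylated by A9, and the enol oxygen of the resulting alkynyl diketone closes 6-endo-dig to the dihydroflavone A10. Dehydrogenation of C5–C6 then gives 19.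
- For: each operation is of a known type (α'-acylation of a vinylogous ester, ynone-to-pyranone closure, dehydrogenation), the 1,2,3-pattern is fixed by the dione, and the route is convergent. On precedent and convergence it is stronger than the chosen route.
- Against: A8 contains the hard bond itself (dione C2 to butenolide C3'), so the difficulty is moved and not removed. The butenolide must survive a stoichiometric lithium amide and a reactive enolate, with conjugate addition at C4' and attack on the lactone carbonyl as risks. The acylation product is more acidic than A8 and consumes extra base, and the end needs an external oxidant on a ring bearing an enol ether.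
- Comparison: the chosen strategy offers a ring A that aromatises by condensation alone, with the oxidation level stored in the acetal, and keeps the base-sensitive butenolide out of every strongly basic step by making it last.

Key step: step 5

Remark: 2-methyl-2-[(triethylsilyl)oxy]propanal 14 is assumed not to be a stock item and is made in two steps. Every stereocentre in an intermediate (8, 9, 15 to 18) is transient, so these are racemic mixtures, of diastereomers where two centres are present.

## Route

Step 1
Reactants: 1 pentane-2,4-dione (acetylacetone); 2 methyl benzoate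
Product: 3 1-phenylhexane-1,3,5-trione
Conditions: NaH (4 equiv), 1,2-dimethoxyethane, reflux; then aq. HCl, 0 °C
Reagents that add atoms: none
Why: Claisen-type aroylation of the terminal methyl of a 1,3-diketone through its dianion forms C2–C3. The ester cannot enolise or self-condense, and the triketone is protected in the flask as its polyanion.

Step 2
Reactants: 3 1-phenylhexane-1,3,5-trione
Product: 4 2-methyl-6-phenyl-4H-pyran-4-one
Conditions: conc. H2SO4, 0 °C to rt; poured onto ice
Reagents that add atoms: none
Why: Acid-catalysed cyclodehydration of a 1,3,5-triketone: the enol oxygen of one terminal carbonyl adds to the other and water is lost. Only one 4-pyranone can form from this chain.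

Step 3
Reactants: 4 2-methyl-6-phenyl-4H-pyran-4-one; 5 methyl 3,3-dimethoxypropanoate
Product: 6 2-(4,4-dimethoxy-2-oxobutyl)-6-phenyl-4H-pyran-4-one
Conditions: 4 (2.0 equiv), LiN(i-Pr)2 (2.0 equiv), THF, −78 °C; then 5 (1.0 equiv), −78 to −30 °C; AcOH, −78 °C
Reagents that add atoms: none
Why: Lateral (vinylogous) deprotonation of the 2-methyl group of a 4-pyranone, then Claisen acylation of the anion at its exocyclic carbon by the ester, forms C8–C7. The second equivalent of anion deprotonates the more acidic product and so shields it from further attack; the 4 set free is recovered.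

Step 4
Reactants: 6 2-(4,4-dimethoxy-2-oxobutyl)-6-phenyl-4H-pyran-4-one; 7 methyl bromoacetate
Product: 8 methyl 6,6-dimethoxy-4-oxo-3-(4-oxo-6-phenyl-4H-pyran-2-yl)hexanoate (racemic, labile methine)
Conditions: NaH (1.05 equiv), THF, 0 °C; then 7 (1.05 equiv), 0 °C to rt
Reagents that add atoms: none
Why: SN2 C-alkylation of the doubly stabilised C8 carbanion (flanked by the C7 ketone and the pyranone, a vinylogous 1,3-dicarbonyl) with a reactive α-halo ester. The new C8 centre is not controlled and need not be, since it becomes an aromatic carbon in step 5.

Step 5
Reactants: 8 methyl 6,6-dimethoxy-4-oxo-3-(4-oxo-6-phenyl-4H-pyran-2-yl)hexanoate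
Product: 10 methyl 2-(7-hydroxy-4-oxo-2-phenyl-4H-chromen-8-yl)acetate, via tetrahydrochromenedione ester 9 (not isolated)
Conditions: TsOH·H2O (0.3 equiv), toluene/MeOH (10:1), 70 °C, 0.02 M
Reagents that add atoms: none
Why: Proposed new method: acid ionises the acetal of 8 to the C5 oxocarbenium ion (or, with the water of the catalyst hydrate, to the aldehyde), while protonation of the pyranone carbonyl and loss of the doubly activated C8 proton give the 2-alkylidene-4-hydroxypyran dienol, a push-pull tautomer whose enol β-carbon is pyranone C3 (future C4a); this carbon attacks C5, forming C4a–C5 and closing ring A as 9. The closure is exo-trig at the carbonyl-derived carbon, and is 6-(enolexo) if the C4 dienol is the nucleophile or 6-(enolendo) if the ring enol ether O1–C8a=C4a reacts directly, both allowed modes. Elimination of methanol across C5–C6, activated by the C7 ketone, and enolisation of C7 toward C8 then aromatise ring A as the 7-phenol without any oxidant. The closest known reaction types are the biomimetic aldol cyclisation and aromatisation of poly-β-carbonyl chains to resorcinols and the acid-mediated cyclisation of acetals onto enol ethers and electron-rich heteroarenes; closure onto a carbon of an intact 4-pyranone has not been shown. The two stereocentres of 9 (C5 and C8) are erased on aromatisation, so no element of stereocontrol is needed. The step needs regioselectivity among the folding modes of the chain: the pyranone ties up the C2, C4 and C8a carbonyls, the γ-carbon C8 could reach C5 only through a four-membered ring, and the ester arm is inert in acid, so C4a-to-C5 is the only six-membered carbocyclisation open. Methanol as co-solvent keeps the ortho-hydroxyaryl acetate as its methyl ester and not as the five-membered aryl lactone, and high dilution disfavours intermolecular aldol reaction at C8.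

Step 6
Reactants: 10 methyl 2-(7-hydroxy-4-oxo-2-phenyl-4H-chromen-8-yl)acetate
Product: 11 methyl 2-(7-methoxy-4-oxo-2-phenyl-4H-chromen-8-yl)acetate
Conditions: MeI (1.5 equiv), K2CO3 (2 equiv), acetone, 50 °C
Reagents that add atoms: iodomethane, CI
Why: Williamson ether synthesis. The 7-hydroxyl, para to the C4 carbonyl, is deprotonated by carbonate while the arylacetate CH2 is not, so only oxygen is methylated.

Step 7
Reactants: 12 methyl 2-hydroxy-2-methylpropanoate
Product: 13 methyl 2-methyl-2-[(triethylsilyl)oxy]propanoate
Conditions: Et3SiCl (1.3 equiv), imidazole (2.5 equiv), DMAP (0.1 equiv), DMF, rt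
Reagents that add atoms: chlorotriethylsilane, CC[Si](Cl)(CC)CC
Why: Silyl ether formation on a tertiary alcohol under nucleophilic catalysis. The triethylsilyl group is small enough to go on and is removed by mild acid in step 10.

Step 8
Reactants: 13 methyl 2-methyl-2-[(triethylsilyl)oxy]propanoate
Product: 14 2-methyl-2-[(triethylsilyl)oxy]propanal
Conditions: i-Bu2AlH (1.1 equiv), CH2Cl2, −78 °C; aq. KNaC4H4O6
Reagents that add atoms: none
Why: Partial reduction of an ester to the aldehyde. The aluminium hemiacetal is held at −78 °C by chelation to the α-silyloxy oxygen and collapses only on work-up.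

Step 9
Reactants: 11 methyl 2-(7-methoxy-4-oxo-2-phenyl-4H-chromen-8-yl)acetate; 14 2-methyl-2-[(triethylsilyl)oxy]propanal
Product: 15 methyl 3-hydroxy-2-(7-methoxy-4-oxo-2-phenyl-4H-chromen-8-yl)-4-methyl-4-[(triethylsilyl)oxy]pentanoate (racemic mixture of diastereomers)
Conditions: LiN(SiMe3)2 (1.1 equiv), THF, −78 °C; then 14 (1.5 equiv), −78 °C; AcOH, −78 °C
Reagents that add atoms: none
Why: Aldol addition of a lithium ester enolate to a non-enolisable aldehyde forms C3'–C4'. The amide base is strong enough for the arylacetate α-hydrogen but not for the chromone C3–H, and it does not add to C2. The two new stereocentres (C3', C4') form without control and are both removed in step 11.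

Step 10
Reactants: 15 methyl 3-hydroxy-2-(7-methoxy-4-oxo-2-phenyl-4H-chromen-8-yl)-4-methyl-4-[(triethylsilyl)oxy]pentanoate
Product: 17 4-hydroxy-3-(7-methoxy-4-oxo-2-phenyl-4H-chromen-8-yl)-5,5-dimethyldihydrofuran-2(3H)-one, via diol ester 16 (not isolated)
Conditions: TsOH·H2O (0.2 equiv), MeOH, rt; then toluene, 50 °C
Reagents that add atoms: none
Why: Acid methanolysis of the silyl ether, then acid-catalysed lactonisation of the tertiary alcohol onto the methyl ester, forms O1'–C2'. The five-membered ring and the gem-dimethyl group favour closure, and acid avoids the retro-aldol cleavage that base would invite.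

Step 11
Reactants: 17 4-hydroxy-3-(7-methoxy-4-oxo-2-phenyl-4H-chromen-8-yl)-5,5-dimethyldihydrofuran-2(3H)-one
Product: 19 3-(7-methoxy-4-oxo-2-phenyl-4H-chromen-8-yl)-5,5-dimethylfuran-2(5H)-one, via lactone mesylate 18 (not isolated)
Conditions: MsCl (2 equiv), Et3N (5 equiv), DMAP (0.1 equiv), CH2Cl2, 0 °C to rt
Reagents that add atoms: none
Why: Mesylation of the C4' hydroxyl, then E1cB elimination through the lactone enolate, whose C3' hydrogen is acidified by the aryl group and the carbonyl. C5' is quaternary, so only the conjugated C3'=C4' double bond can form, and both stereocentres vanish.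

## Compound list

1 | pentane-2,4-dione (acetylacetone) | CC(=O)CC(C)=O | starting material
2 | methyl benzoate | COC(=O)c1ccccc1 | starting material
3 | 1-phenylhexane-1,3,5-trione | CC(=O)CC(=O)CC(=O)c1ccccc1 | intermediate
4 | 2-methyl-6-phenyl-4H-pyran-4-one | Cc1cc(=O)cc(-c2ccccc2)o1 | intermediate
5 | methyl 3,3-dimethoxypropanoate | COC(=O)CC(OC)OC | starting material
6 | 2-(4,4-dimethoxy-2-oxobutyl)-6-phenyl-4H-pyran-4-one | COC(OC)CC(=O)Cc1cc(=O)cc(-c2ccccc2)o1 | intermediate
7 | methyl bromoacetate | COC(=O)CBr | starting material
8 | methyl 6,6-dimethoxy-4-oxo-3-(4-oxo-6-phenyl-4H-pyran-2-yl)hexanoate (racemic) | COC(=O)CC(C(=O)CC(OC)OC)c1cc(=O)cc(-c2ccccc2)o1 | intermediate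
9 | methyl 2-(5-methoxy-4,7-dioxo-2-phenyl-5,6,7,8-tetrahydro-4H-chromen-8-yl)acetate (racemic diastereomer mixture) | COC(=O)CC1C(=O)CC(OC)C2=C1OC(c1ccccc1)=CC2=O | intermediate (not isolated)
10 | methyl 2-(7-hydroxy-4-oxo-2-phenyl-4H-chromen-8-yl)acetate | COC(=O)Cc1c(O)ccc2c(=O)cc(-c3ccccc3)oc12 | intermediate
11 | methyl 2-(7-methoxy-4-oxo-2-phenyl-4H-chromen-8-yl)acetate | COC(=O)Cc1c(OC)ccc2c(=O)cc(-c3ccccc3)oc12 | intermediate
12 | methyl 2-hydroxy-2-methylpropanoate | COC(=O)C(C)(C)O | starting material
13 | methyl 2-methyl-2-[(triethylsilyl)oxy]propanoate | COC(=O)C(C)(C)O[Si](CC)(CC)CC | intermediate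
14 | 2-methyl-2-[(triethylsilyl)oxy]propanal | CC[Si](CC)(CC)OC(C)(C)C=O | intermediate
15 | methyl 3-hydroxy-2-(7-methoxy-4-oxo-2-phenyl-4H-chromen-8-yl)-4-methyl-4-[(triethylsilyl)oxy]pentanoate (racemic diastereomer mixture) | COC(=O)C(c1c(OC)ccc2c(=O)cc(-c3ccccc3)oc12)C(O)C(C)(C)O[Si](CC)(CC)CC | intermediate
16 | methyl 3,4-dihydroxy-2-(7-methoxy-4-oxo-2-phenyl-4H-chromen-8-yl)-4-methylpentanoate (racemic diastereomer mixture) | COC(=O)C(c1c(OC)ccc2c(=O)cc(-c3ccccc3)oc12)C(O)C(C)(C)O | intermediate (not isolated)
17 | 4-hydroxy-3-(7-methoxy-4-oxo-2-phenyl-4H-chromen-8-yl)-5,5-dimethyldihydrofuran-2(3H)-one (racemic diastereomer mixture) | COc1ccc2c(=O)cc(-c3ccccc3)oc2c1C1C(O)C(C)(C)OC1=O | intermediate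
18 | 4-(7-methoxy-4-oxo-2-phenyl-4H-chromen-8-yl)-2,2-dimethyl-5-oxotetrahydrofuran-3-yl methanesulfonate (racemic diastereomer mixture) | COc1ccc2c(=O)cc(-c3ccccc3)oc2c1C1C(OS(C)(=O)=O)C(C)(C)OC1=O | intermediate (not isolated)
19 | 3-(7-methoxy-4-oxo-2-phenyl-4H-chromen-8-yl)-5,5-dimethylfuran-2(5H)-one | COc1ccc2c(=O)cc(-c3ccccc3)oc2c1C1=CC(C)(C)OC1=O | target

## Step count and least certain steps

Total: 11 steps. Longest linear sequence: 9 steps (steps 1 to 6 and 9 to 11); steps 7 and 8 form a two-step branch to 14.

**Step 5 (key step, proposed new method).** The pyranone carbon C4a may be too weak a nucleophile. The activated chain end would then be used up by intermolecular aldol reaction at C8, by retro-Claisen loss of the C5 carbon, or by simple elimination to a vinylogous ester that does not close. Lactonisation of the product onto the 7-hydroxyl is a lesser risk. The fallback gives up the fold, takes ring A from a resorcinol, and uses only known chemistry. It sets out from methyl benzoate 2 and returns at 11: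
- The lithium polyanion of 2,4-dihydroxyacetophenone (LiN(SiMe3)2, 4 equiv, THF) undergoes Claisen condensation with 2 to give 1-(2,4-dihydroxyphenyl)-3-phenylpropane-1,3-dione F1.
- Cyclodehydration (H2SO4, AcOH, 100 °C) gives 7-hydroxy-2-phenyl-4H-chromen-4-one F2.
- O-Allylation (allyl bromide, K2CO3, acetone) gives 7-(allyloxy)-2-phenyl-4H-chromen-4-one F3.
- Aromatic Claisen rearrangement (N,N-diethylaniline, 200 °C) places the allyl group on C8, giving 8-allyl-7-hydroxy-2-phenyl-4H-chromen-4-one F4.
- Methylation (MeI, K2CO3) gives 8-allyl-7-methoxy-2-phenyl-4H-chromen-4-one F5.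
- Oxidative cleavage (OsO4 cat., NaIO4, 2,6-lutidine, dioxane/water) gives 2-(7-methoxy-4-oxo-2-phenyl-4H-chromen-8-yl)acetaldehyde F6.
- Pinnick oxidation (NaClO2, NaH2PO4, 2-methyl-2-butene) gives 2-(7-methoxy-4-oxo-2-phenyl-4H-chromen-8-yl)acetic acid F7.
- Esterification (MeI, K2CO3, DMF) gives 11.

**Step 3.** Proton transfer from the α-position of ester 5 to the pyranone anion, followed by β-elimination of methoxide from the ester enolate, would destroy the acylating agent; the acidity of the product also limits conversion. The fallback uses a non-enolisable acyl donor, sets out from 4 and returns at 6. The lithium anion of 4 is acylated with N-methoxy-N-methyl-3-(trimethylsilyl)prop-2-ynamide, whose tetrahedral adduct survives until work-up, giving 2-[2-oxo-4-(trimethylsilyl)but-3-yn-1-yl]-6-phenyl-4H-pyran-4-one F8. K2CO3 in MeOH then removes the silyl group and adds two molecules of methanol across the ynone by double conjugate addition, giving 6.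

**Step 4.** Alkylation on an enolate oxygen in place of C8, and a second alkylation at C8 through proton exchange between product and enolate, would lower the amount of 8. The fallback is a reductive alkylation, sets out from 6 and returns at 8. Knoevenagel condensation of 6 with methyl glyoxylate (L-proline cat., CH2Cl2) gives methyl 6,6-dimethoxy-4-oxo-3-(4-oxo-6-phenyl-4H-pyran-2-yl)hex-2-enoate F9. Diethyl 2,6-dimethyl-1,4-dihydropyridine-3,5-dicarboxylate reduces F9 in the same flask by conjugate hydride transfer, which can give only the mono-C-substituted 8.

**Step 9.** Addition of an enolate whose aryl group is substituted at both ortho positions to an α-quaternary aldehyde may be slow and reversible, with retro-aldol cleavage on warming or during the later acid treatment. The fallback replaces the aldol by alkylation, sets out from 11 and returns at 19: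
- The enolate of 11 (LiN(SiMe3)2, THF, −78 °C) is alkylated with 3-bromo-2-methylpropene to methyl 2-(7-methoxy-4-oxo-2-phenyl-4H-chromen-8-yl)-4-methylpent-4-enoate F10.
- CF3SO3H (cat.) in 1,2-dichloroethane protonates the 1,1-disubstituted alkene and the ester carbonyl captures the tertiary cation, giving 3-(7-methoxy-4-oxo-2-phenyl-4H-chromen-8-yl)-5,5-dimethyldihydrofuran-2(3H)-one F11.
- α-Selenenylation (LiN(SiMe3)2, PhSeBr) gives 3-(7-methoxy-4-oxo-2-phenyl-4H-chromen-8-yl)-5,5-dimethyl-3-(phenylselanyl)dihydrofuran-2(3H)-one F12.
- Oxidation with H2O2 triggers selenoxide syn-elimination toward C4', the only position with β-hydrogens, giving 19.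

## Further compounds

F1 | step 5 | 1-(2,4-dihydroxyphenyl)-3-phenylpropane-1,3-dione | O=C(CC(=O)c1ccccc1)c1ccc(O)cc1O
F2 | step 5 | 7-hydroxy-2-phenyl-4H-chromen-4-one | Oc1ccc2c(=O)cc(-c3ccccc3)oc2c1
F3 | step 5 | 7-(allyloxy)-2-phenyl-4H-chromen-4-one | C=CCOc1ccc2c(=O)cc(-c3ccccc3)oc2c1
F4 | step 5 | 8-allyl-7-hydroxy-2-phenyl-4H-chromen-4-one | C=CCc1c(O)ccc2c(=O)cc(-c3ccccc3)oc12
F5 | step 5 | 8-allyl-7-methoxy-2-phenyl-4H-chromen-4-one | C=CCc1c(OC)ccc2c(=O)cc(-c3ccccc3)oc12
F6 | step 5 | 2-(7-methoxy-4-oxo-2-phenyl-4H-chromen-8-yl)acetaldehyde | O=CCc1c(OC)ccc2c(=O)cc(-c3ccccc3)oc12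
F7 | step 5 | 2-(7-methoxy-4-oxo-2-phenyl-4H-chromen-8-yl)acetic acid | OC(=O)Cc1c(OC)ccc2c(=O)cc(-c3ccccc3)oc12
F8 | step 3 | 2-[2-oxo-4-(trimethylsilyl)but-3-yn-1-yl]-6-phenyl-4H-pyran-4-one | C[Si](C)(C)C#CC(=O)Cc1cc(=O)cc(-c2ccccc2)o1
F9 | step 4 | methyl 6,6-dimethoxy-4-oxo-3-(4-oxo-6-phenyl-4H-pyran-2-yl)hex-2-enoate (alkene geometry not defined) | COC(=O)C=C(C(=O)CC(OC)OC)c1cc(=O)cc(-c2ccccc2)o1
F10 | step 9 | methyl 2-(7-methoxy-4-oxo-2-phenyl-4H-chromen-8-yl)-4-methylpent-4-enoate (racemic) | COC(=O)C(CC(C)=C)c1c(OC)ccc2c(=O)cc(-c3ccccc3)oc12
F11 | step 9 | 3-(7-methoxy-4-oxo-2-phenyl-4H-chromen-8-yl)-5,5-dimethyldihydrofuran-2(3H)-one (racemic) | COc1ccc2c(=O)cc(-c3ccccc3)oc2c1C1CC(C)(C)OC1=O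
F12 | step 9 | 3-(7-methoxy-4-oxo-2-phenyl-4H-chromen-8-yl)-5,5-dimethyl-3-(phenylselanyl)dihydrofuran-2(3H)-one (racemic) | COc1ccc2c(=O)cc(-c3ccccc3)oc2c1C1([Se]c3ccccc3)CC(C)(C)OC1=O
A1 | alternative 1 | 3-methoxy-2-(trimethylsilyl)phenyl trifluoromethanesulfonate | COc1cccc(OS(=O)(=O)C(F)(F)F)c1[Si](C)(C)C
A2 | alternative 1 | 3-methoxybenzyne (3-methoxy-1,2-didehydrobenzene) | COC1=CC=CC#C1
A3 | alternative 1 | 3-methylbut-2-enoic acid | CC(C)=CC(=O)O
A4 | alternative 1 | 5-methoxy-2,2-dimethylchroman-4-one | COc1cccc2OC(C)(C)CC(=O)c12
A5 | alternative 2 | 4-methyl-4-[(4-oxo-2-phenyl-4H-chromen-7-yl)oxy]pent-2-ynoic acid | OC(=O)C#CC(C)(C)Oc1ccc2c(=O)cc(-c3ccccc3)oc2c1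
A6 | alternative 2 | 2-(7-hydroxy-4-oxo-2-phenyl-4H-chromen-8-yl)-4-methylpenta-2,3-dienoic acid | OC(=O)C(=C=C(C)C)c1c(O)ccc2c(=O)cc(-c3ccccc3)oc12
A7 | alternative 2 | 3-(7-hydroxy-4-oxo-2-phenyl-4H-chromen-8-yl)-5,5-dimethylfuran-2(5H)-one | Oc1ccc2c(=O)cc(-c3ccccc3)oc2c1C1=CC(C)(C)OC1=O
A8 | alternative 3 | 3-(2-methoxy-6-oxocyclohex-1-en-1-yl)-5,5-dimethylfuran-2(5H)-one | COC1=C(C2=CC(C)(C)OC2=O)C(=O)CCC1
A9 | alternative 3 | N-methoxy-N-methyl-3-phenylpropiolamide | CON(C)C(=O)C#Cc1ccccc1
A10 | alternative 3 | 3-(7-methoxy-4-oxo-2-phenyl-5,6-dihydro-4H-chromen-8-yl)-5,5-dimethylfuran-2(5H)-one | COC1=C(C3=CC(C)(C)OC3=O)C2=C(CC1)C(=O)C=C(c4ccccc4)O2
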